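Cuts (labdane numbering): C12–C13 (Negishi coupling), C8=C17 (methylenation), C9–C11 and C1–C10 (one flask: anionic oxy-Cope shift, then enolate alkylation), and last C3–C8 and C4–C5 (Diels–Alder reaction).
Forward: ring B comes from 3-methylanisole as a 1-silyloxy-3-methylcyclohexa-1,3-diene. The cycloaddition lays a temporary C3–C4 bridge across C8 and C5. The [3,3] shift breaks C3–C8 and forms C1–C10, which turns that bridge into ring A. The chain then grows by C11–C12, C17 and C13–C16.
Enabling feature: rings A and B are cis-fused at C5–C10, with H5, the C10 methyl and the C4 ester on one face. C10 is followed by C9 (chain cis to that methyl) and by an sp2 C8. This array is the C8=C9 enolate of a cis-decalone, the direct product of the 1,5-diene C1=C2–C3–C8(O−)–C9=C10 held in an endo-vinyl bicyclo[2.2.2]octenol.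
Stereochemistry: the catalytic enantioselective endo Diels–Alder reaction sets C4 and C5 (plus the sacrificial C3 and C8). The suprafacial boat shift relays them to C10, and β-face alkylation of the folded enolate sets C9.
The E-configured C13=C14 bond comes from trans-hydroalumination/iodination of but-2-yne-1,4-diol and is carried through the coupling with retention.
Key step: step 9

Assumption: the SMILES is taken literally as the A/B-cis (5β-H) labdane, (4S,5S,9S,10R) with a 13E alkene; the (R) antipode of the catalyst in step 6 is assigned from the formyl C–H···O binding model for enals, and the (S) antipode is equally accessible should the sense be the reverse.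

Step 1
Reactants: 1 3-methylanisole
Product: 2 1-methoxy-5-methylcyclohexa-1,4-diene
Conditions: Li, NH3 (l), t-BuOH, THF, −78 → −33 °C
Reagents that add atoms: none
Why: Birch reduction: electron transfer and protonation leave the methoxy- and methyl-bearing carbons sp2, so the unconjugated 2,5-dihydro isomer should form; no stereocentre arises.

Step 2
Reactants: 2 1-methoxy-5-methylcyclohexa-1,4-diene
Product: 3 3-methylcyclohex-3-en-1-one
Conditions: oxalic acid (cat.), THF/H2O, rt
Reagents that add atoms: water, O
Why: Mild acid-catalysed enol ether hydrolysis: protonation of the electron-rich enol ether is much faster than migration of the trisubstituted alkene, so the β,γ-unsaturated ketone should stay unconjugated.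

Step 3
Reactants: 3 3-methylcyclohex-3-en-1-one
Product: 4 1-(tert-butyldimethylsilyloxy)-3-methylcyclohexa-1,3-diene
Conditions: t-BuMe2SiOTf, Et3N, CH2Cl2, −78 → 0 °C
Reagents that add atoms: tert-butyldimethylsilyl triflate, CC(C)(C)[Si](C)(C)OS(=O)(=O)C(F)(F)F
Why: Soft enolisation (silyl triflate/amine): the O-silylated oxocarbenium ion loses its most acidic proton, the C2–H that is both α to the carbonyl and allylic, which should give the linear 1-silyloxy-1,3-diene rather than the cross-conjugated isomer expected from 3-methylcyclohex-2-enone.

Step 4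
Reactants: 5 3-methylfuran-2-carboxylic acid
Product: 7 5-hydroxy-3-methylfuran-2(5H)-one, via furan endoperoxide 6 (not isolated)
Conditions: O2, hν (visible), 5,10,15,20-tetraphenylporphyrin (cat.), CH2Cl2, 0 °C
Reagents that add atoms: oxygen, O=O
Why: Singlet-oxygen [4+2] cycloaddition across C2 and C5 of the furan, then decarboxylative fragmentation of the endoperoxide, which turns the former C2 into the lactone carbonyl next to the methyl-bearing carbon; the hemiacetal centre is racemic and disappears in step 5.

Step 5
Reactants: 7 5-hydroxy-3-methylfuran-2(5H)-one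
Product: 9 methyl (Z)-2-methyl-4-oxobut-2-enoate, via open-chain formyl acid 8 (not isolated)
Conditions: CH2N2 (1.0 equiv, slow addition), Et2O, −20 °C
Reagents that add atoms: diazomethane, C=[N+]=[N-]
Why: Diazomethane esterification: only the carboxylic acid tautomer is acidic enough to protonate CH2N2, so the ring–chain equilibrium drains to the open methyl ester, and the cold, neutral medium and exact stoichiometry should keep the Z geometry inherited from the ring and avoid pyrazoline formation.

Step 6
Reactants: 4 1-(tert-butyldimethylsilyloxy)-3-methylcyclohexa-1,3-diene; 9 methyl (Z)-2-methyl-4-oxobut-2-enoate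
Product: 10 methyl (1S,2R,3R,4S)-4-(tert-butyldimethylsilyloxy)-3-formyl-2,6-dimethylbicyclo[2.2.2]oct-5-ene-2-carboxylate (formyl and ester endo, syn to the C5=C6 bridge)
Conditions: (R)-3,3-diphenyl-1-(2-methylphenyl)tetrahydro-1H,3H-pyrrolo[1,2-c][1,3,2]oxazaborole (20 mol %), (CF3SO2)2NH (18 mol %), CH2Cl2, −78 °C
Reagents that add atoms: none
Why: Catalytic enantioselective Diels–Alder reaction: the oxazaborolidinium ion binds the formyl oxygen of 9, so labdane C4 (β to the formyl group, largest LUMO coefficient) bonds to the most nucleophilic diene terminus C5 and the formyl-bearing C3 bonds to the silyloxy terminus C8 ("ortho" orientation), the Z geometry and the endo rule place formyl and ester together over the nascent C9=C10 bond with the methyl exo, and the shielding aryl group of the catalyst leaves one enantiotopic face of 9 open, which sets C3, C4, C5 and C8 in one event.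

Step 7
Reactants: 10 bicyclic silyloxy aldehyde
Product: 11 methyl (1S,2R,3R,4S)-4-(tert-butyldimethylsilyloxy)-3-ethenyl-2,6-dimethylbicyclo[2.2.2]oct-5-ene-2-carboxylate
Conditions: Ph3PCH3Br, KN(SiMe3)2, THF, 0 °C; then 10, −78 → 0 °C
Reagents that add atoms: methyltriphenylphosphonium bromide, C[P+](c1ccccc1)(c1ccccc1)c1ccccc1.[Br-]
Why: Wittig methylenation: addition of the unstabilised ylide to the aldehyde is faster than enolisation of the hindered C3–H, β-elimination of the bridgehead silyloxy group is barred by Bredt's rule and the silyl ether blocks retro-aldol cleavage, so the endo configuration at C3 should be kept.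

Step 8
Reactants: 11 endo-vinyl bridgehead silyl ether
Product: 12 methyl (1S,2R,3R,4S)-3-ethenyl-4-hydroxy-2,6-dimethylbicyclo[2.2.2]oct-5-ene-2-carboxylate
Conditions: Bu4NF, AcOH (1:1), THF, rt → 40 °C
Reagents that add atoms: none
Why: Fluoride desilylation driven by Si–F bond formation: the acetic acid buffer keeps the bridgehead oxygen protonated, and lactonisation onto the C4 ester is geometrically excluded because the C8–O bond is antiperiplanar to C3–C4.

Step 9
Reactants: 12 endo-vinyl bridgehead alcohol; 13 methyl bromoacetate
Product: 16 dimethyl 8-oxo-13,14,15,16,17-pentanor-5β-labd-2-ene-12,19-dioate, via potassium alkoxide 14 (not isolated), via potassium enolate 15 (not isolated)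
Conditions: KH (1.05 equiv), 18-crown-6, THF, 0 → 25 °C; then 13, −78 °C
Reagents that add atoms: none
Why: KH converts 12 into the bridgehead C8 alkoxide 14, whose 1,5-diene C1=C2–C3–C8–C9=C10 is locked by the bicycle in a boat array with the endo vinyl group lying over the C9=C10 bridge, so the charge-accelerated [3,3] shift forms C1–C10, breaks C3–C8 and delivers the C8=C9 potassium enolate 15, which then displaces bromide from 13 by SN2 C-alkylation (C9–C11). The closest known reaction type is the anionic oxy-Cope rearrangement of endo-vinylbicyclo[2.2.2]oct-5-en-2-ols to cis-decalones with trapping of the regiodefined enolate; here the oxido group sits on the bridgehead, which is still position 3 of the same hexadiene. Ring A (C1, C2, C3, C4, C5, C10) closes as a six-membered ring by the sigmatropic C1–C10 bond formation through the boat transition state, a bicyclo[2.2.2] to bicyclo[4.4.0] reorganisation rather than an ionic exo or endo cyclisation, while the C3–C8 scission releases ring B. C10 is set because C1 can reach only the face of C9=C10 that looks at the C3–C4 bridge, which leaves the methyl cis to H5 (cis fusion); C9 is set because the α face of the enolate is covered by C1 and by the fully substituted C4 of the folded ring A, so 13 should enter axially from the β face, anti to the C10–C1 bond and cis to the C10 methyl. The step needs the [3,3] path to beat cycloreversion, 1,3-shift and fragmentation, which is secured by the enforced contact of C1 and C10, the unsubstituted vinyl terminus and the absence of a carbonyl group at C3 that could turn the scission into a retro-aldol. It also needs C-alkylation at C9 only, which is secured by the soft, reactive bromide, by KH leaving no proton source that could move the enolate to C7, and by the C4 ester having no α-hydrogen.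

Step 10
Reactants: 16 unsaturated keto diester
Product: 17 dimethyl 8-oxo-13,14,15,16,17-pentanor-5β-labdane-12,19-dioate
Conditions: H2 (1 atm), 10% Pd/C, EtOAc, rt
Reagents that add atoms: none
Why: Heterogeneous catalytic hydrogenation of the cis-disubstituted C2=C3 bond, the only alkene present; the neutral medium leaves the ketone and the epimerisable C9 untouched and no stereocentre is created.

Step 11
Reactants: 17 saturated keto diester
Product: 18 dimethyl 13,14,15,16-tetranor-5β-labd-8(17)-ene-12,19-dioate
Conditions: Zn, CH2Br2, TiCl4 (pre-aged reagent), THF/CH2Cl2, 0 °C → rt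
Reagents that add atoms: dibromomethane, BrCBr
Why: Takai–Lombardo methylenation: the gem-dimetallic methylene reagent is nucleophilic but not basic, attacks ketones and ignores esters, so C8=C17 should be installed without epimerisation at C9, which is configurationally fixed from here on.

Step 12
Reactants: 18 8(17)-methylene diester
Product: 19 methyl 12-hydroxy-13,14,15,16-tetranor-5β-labd-8(17)-en-19-oate
Conditions: i-Bu2AlH (2.2 equiv), CH2Cl2, −78 → −20 °C; aq. potassium sodium tartrate
Reagents that add atoms: none
Why: Sterically governed chemoselective ester reduction: the unhindered C12 ester is reduced while the C19 ester on the quaternary, neopentyl-type C4 is shielded, and at low temperature the hydride does not add to C8=C17 (a borohydride/ester combination could hydroborate it).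

Step 13
Reactants: 19 C12 primary alcohol
Product: 20 methyl 12-iodo-13,14,15,16-tetranor-5β-labd-8(17)-en-19-oate
Conditions: I2, PPh3, imidazole, CH2Cl2, 0 °C
Reagents that add atoms: iodine, II
Why: Appel-type iodination: SN2 displacement of the alkoxyphosphonium ion by iodide at the primary C12, with iodine consumed by the phosphine before it can touch the alkene.

Step 14
Reactants: 21 but-2-yne-1,4-diol
Product: 23 (Z)-2-iodobut-2-ene-1,4-diol, via cyclic alkenylaluminate 22 (not isolated)
Conditions: NaAlH2(OCH2CH2OMe)2 (2.2 equiv), THF, 0 °C → rt; then I2, THF, −78 → 0 °C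
Reagents that add atoms: iodine, II
Why: Hydroxyl-directed trans-hydroalumination of a propargylic alcohol followed by iodinolysis of the C–Al bond with retention: H and Al add anti, so the two CH2OH groups end up trans and iodine cis to the distal CH2OH, and the symmetry of 21 removes any regiochemical question.

Step 15
Reactants: 23 (Z)-2-iodobut-2-ene-1,4-diol
Product: 24 (Z)-1,4-bis(tert-butyldimethylsilyloxy)-2-iodobut-2-ene
Conditions: t-BuMe2SiCl, imidazole, DMF, rt
Reagents that add atoms: tert-butyldimethylsilyl chloride, CC(C)(C)[Si](C)(C)Cl
Why: Standard imidazole-promoted silylation of two primary allylic alcohols, which does not affect the iodoalkene geometry.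

Step 16
Reactants: 20 C12 primary iodide; 24 (Z)-iodoalkene bis-silyl ether
Product: 26 methyl (13E)-15,16-bis(tert-butyldimethylsilyloxy)-5β-labda-8(17),13-dien-19-oate, via alkylzinc iodide 25 (not isolated)
Conditions: Zn dust (activated with cat. BrCH2CH2Br/Me3SiCl), LiCl, THF, 25–40 °C; then 24, PdCl2(dppf) (5 mol %; dppf = 1,1'-bis(diphenylphosphino)ferrocene), THF, rt → 40 °C
Reagents that add atoms: none
Why: Negishi sp3–sp2 coupling: LiCl-assisted zinc insertion tolerates the ester and the 1,1-disubstituted alkene, zerovalent palladium inserts into the alkenyl C–I bond with retention, and the wide-bite-angle ligand makes reductive elimination faster than β-hydride elimination, so C12 takes the place of iodine cis to C15.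

Step 17
Reactants: 26 bis-silyl ether
Product: 27 methyl (13E)-15,16-dihydroxy-5β-labda-8(17),13-dien-19-oate (target)
Conditions: HF·pyridine, pyridine/THF, 0 °C → rt
Reagents that add atoms: none
Why: Fluoride desilylation of two primary allylic silyl ethers under buffered conditions that leave the hindered methyl ester, both alkenes and all four stereocentres unchanged.

Compound list
1 | 3-methylanisole | COc1cccc(C)c1 | starting material
2 | 1-methoxy-5-methylcyclohexa-1,4-diene | COC1=CCC=C(C)C1 | intermediate
3 | 3-methylcyclohex-3-en-1-one | CC1=CCCC(=O)C1 | intermediate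
4 | 1-(tert-butyldimethylsilyloxy)-3-methylcyclohexa-1,3-diene | CC1=CCCC(O[Si](C)(C)C(C)(C)C)=C1 | intermediate
5 | 3-methylfuran-2-carboxylic acid | Cc1ccoc1C(=O)O | starting material
6 | 6-methyl-2,3,7-trioxabicyclo[2.2.1]hept-5-ene-1-carboxylic acid (racemic furan endoperoxide) | CC1=CC2OOC1(C(=O)O)O2 | intermediate (not isolated)
7 | 5-hydroxy-3-methylfuran-2(5H)-one (racemic hemiacetal) | CC1=CC(O)OC1=O | intermediate
8 | (Z)-2-methyl-4-oxobut-2-enoic acid (open-chain tautomer of 7) | O=C/C=C(/C)C(=O)O | intermediate (not isolated)
9 | methyl (Z)-2-methyl-4-oxobut-2-enoate (formyl and ester cis) | O=C/C=C(/C)C(=O)OC | intermediate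
10 | methyl (1S,2R,3R,4S)-4-(tert-butyldimethylsilyloxy)-3-formyl-2,6-dimethylbicyclo[2.2.2]oct-5-ene-2-carboxylate, formyl and ester endo | O=C[C@@H]1[C@](C)(C(=O)OC)[C@H]2CC[C@]1(O[Si](C)(C)C(C)(C)C)C=C2C | intermediate
11 | methyl (1S,2R,3R,4S)-4-(tert-butyldimethylsilyloxy)-3-ethenyl-2,6-dimethylbicyclo[2.2.2]oct-5-ene-2-carboxylate, vinyl and ester endo | C=C[C@@H]1[C@](C)(C(=O)OC)[C@H]2CC[C@]1(O[Si](C)(C)C(C)(C)C)C=C2C | intermediate
12 | methyl (1S,2R,3R,4S)-3-ethenyl-4-hydroxy-2,6-dimethylbicyclo[2.2.2]oct-5-ene-2-carboxylate, vinyl and ester endo | C=C[C@@H]1[C@](C)(C(=O)OC)[C@H]2CC[C@]1(O)C=C2C | intermediate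
13 | methyl bromoacetate | COC(=O)CBr | starting material
14 | potassium bridgehead (C8) alkoxide of 12 | C=C[C@@H]1[C@](C)(C(=O)OC)[C@H]2CC[C@]1([O-])C=C2C.[K+] | intermediate (not isolated)
15 | potassium C8=C9 enolate of the cis-fused 8-oxo-labd-2-ene core (H5, C10 methyl and C4 ester β) | [K+].[O-]C1=C[C@@]2(C)CC=C[C@](C)(C(=O)OC)[C@H]2CC1 | intermediate (not isolated)
16 | dimethyl 8-oxo-13,14,15,16,17-pentanor-5β-labd-2-ene-12,19-dioate (cis-decalin; H5, C10 methyl, C4 ester and C9 CH2CO2Me all β; H9 and C4 methyl α) | O=C1CC[C@H]2[C@](C)(CC=C[C@]2(C)C(=O)OC)[C@H]1CC(=O)OC | intermediate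
17 | dimethyl 8-oxo-13,14,15,16,17-pentanor-5β-labdane-12,19-dioate (configuration as in 16) | O=C1CC[C@H]2[C@](C)(CCC[C@]2(C)C(=O)OC)[C@H]1CC(=O)OC | intermediate
18 | dimethyl 13,14,15,16-tetranor-5β-labd-8(17)-ene-12,19-dioate (configuration as in 16) | C=C1CC[C@H]2[C@](C)(CCC[C@]2(C)C(=O)OC)[C@H]1CC(=O)OC | intermediate
19 | methyl 12-hydroxy-13,14,15,16-tetranor-5β-labd-8(17)-en-19-oate | C=C1CC[C@H]2[C@](C)(CCC[C@]2(C)C(=O)OC)[C@H]1CCO | intermediate
20 | methyl 12-iodo-13,14,15,16-tetranor-5β-labd-8(17)-en-19-oate | C=C1CC[C@H]2[C@](C)(CCC[C@]2(C)C(=O)OC)[C@H]1CCI | intermediate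
21 | but-2-yne-1,4-diol | OCC#CCO | starting material
22 | disodium cyclic alkenylaluminate (2,5-dihydro-1,2-oxaaluminole; Al on C2, cis to C4; second oxygen bound to a hydridoaluminate) | [Na+].[Na+].COCCO[Al-]1(OCCOC)OCC=C1CO[AlH-](OCCOC)OCCOC | intermediate (not isolated)
23 | (Z)-2-iodobut-2-ene-1,4-diol (CH2OH groups trans) | I/C(=C\CO)CO | intermediate
24 | (Z)-1,4-bis(tert-butyldimethylsilyloxy)-2-iodobut-2-ene | I/C(=C\CO[Si](C)(C)C(C)(C)C)CO[Si](C)(C)C(C)(C)C | intermediate
25 | methyl 12-(iodozincio)-13,14,15,16-tetranor-5β-labd-8(17)-en-19-oate | C=C1CC[C@H]2[C@](C)(CCC[C@]2(C)C(=O)OC)[C@H]1CC[Zn]I | intermediate (not isolated)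
26 | methyl (13E)-15,16-bis(tert-butyldimethylsilyloxy)-5β-labda-8(17),13-dien-19-oate | C=C1CC[C@H]2[C@](C)(CCC[C@]2(C)C(=O)OC)[C@H]1CC/C(=C\CO[Si](C)(C)C(C)(C)C)CO[Si](C)(C)C(C)(C)C | intermediate
27 | methyl (4S,5S,9S,10R,13E)-15,16-dihydroxy-5β-labda-8(17),13-dien-19-oate (CNP0282002.1) | C=C1CC[C@H]2[C@](C)(CCC[C@]2(C)C(=O)OC)[C@H]1CC/C(=C\CO)CO | target

Total step count: 17. Longest linear sequence: 13 steps (steps 1–3, 6–13, 16, 17).

Steps most likely to fail

Step 9.
- What may go wrong: the crown-activated potassium enolate may exchange protons with the keto ester as it forms. That would move the enolate towards C7, erode the C9 configuration and open the way to double alkylation or O-alkylation. If the shift needs warming, alkoxide-driven cycloreversion may also drain the alkoxide.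
- Fallback: the shift and the capture are separated. Setting out from 12, the same KH/18-crown-6 rearrangement is quenched at −78 °C with Me3SiCl/Et3N to give the regiodefined trimethylsilyl enol ether F1, which is isolated. Fluoride-triggered alkylation of F1 with 13 (anhydrous benzyltrimethylammonium fluoride, 4 Å molecular sieves, THF) unmasks the nucleophile only as fast as it is consumed. With the same β-face preference, this should come back to the route at 16.

Step 6.
- What may go wrong: enantiofacial or endo/exo discrimination may be insufficient with a trisubstituted, doubly activated dienophile whose C4 methyl meets the ethano bridge. Other risks are acid-induced Z to E isomerisation of the dienophile, protodesilylation of the diene, and 1,2-attack of the dienol ether on the activated formyl group.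
- Fallback: racemic cycloaddition followed by resolution. Setting out from 4 and 9, the cycloaddition is promoted by Me2AlCl (CH2Cl2, −78 °C) and gives 10 together with its mirror-image adduct F2. Condensation of the mixture with (1R,2R)-N,N'-dimethyl-1,2-diphenylethane-1,2-diamine (4 Å molecular sieves, Et2O) gives the imidazolidine F3 and the diastereomeric imidazolidine F4, which are separated by chromatography or crystallisation. Mild hydrolysis of F3 (dilute aqueous citric acid/Et2O) comes back to the route at 10 as a single enantiomer.

Step 16.
- What may go wrong: zinc insertion may be slow or incomplete, the alkylzinc may be protonated, β-hydride elimination may follow transmetalation, or the alkene geometry may be partly lost.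
- Fallback: the trisubstituted alkene is built by olefination instead of being imported.
  - Setting out from 20, alkylation of sodium triethyl phosphonoacetate (NaH, DMF, 50 °C) gives the phosphonate F5 (epimers at C13, of no consequence).
  - Horner–Wadsworth–Emmons reaction of F5 with (tert-butyldimethylsilyloxy)acetaldehyde (NaH, THF, 0 °C) should give the (E)-enoate F6, in which C15 lies trans to the ester carbon C16 and cis to C12, as required.
  - i-Bu2AlH (CH2Cl2, −78 °C) reduces the conjugated ester to the mono-silylated diol F7 while the hindered C19 ester is spared.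
  - HF·pyridine as in step 17 comes back to the route at 27.

Further compounds
F1 | step 9 | trimethylsilyl enol ether (C8=C9) of the cis-fused 8-oxo-labd-2-ene core | C[Si](C)(C)OC1=C[C@@]2(C)CC=C[C@](C)(C(=O)OC)[C@H]2CC1
F2 | step 6 | mirror-image adduct, methyl (1R,2S,3S,4R)-4-(tert-butyldimethylsilyloxy)-3-formyl-2,6-dimethylbicyclo[2.2.2]oct-5-ene-2-carboxylate | O=C[C@H]1[C@@](C)(C(=O)OC)[C@@H]2CC[C@@]1(O[Si](C)(C)C(C)(C)C)C=C2C
F3 | step 6 | (4R,5R)-1,3-dimethyl-4,5-diphenylimidazolidin-2-yl derivative of 10 | CN3[C@H](c4ccccc4)[C@@H](c4ccccc4)N(C)C3[C@@H]1[C@](C)(C(=O)OC)[C@H]2CC[C@]1(O[Si](C)(C)C(C)(C)C)C=C2C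
F4 | step 6 | (4R,5R)-1,3-dimethyl-4,5-diphenylimidazolidin-2-yl derivative of F2 | CN3[C@H](c4ccccc4)[C@@H](c4ccccc4)N(C)C3[C@H]1[C@@](C)(C(=O)OC)[C@@H]2CC[C@@]1(O[Si](C)(C)C(C)(C)C)C=C2C
F5 | step 16 | C13 diethyl phosphonate ethyl ester from alkylation of triethyl phosphonoacetate with 20 | C=C1CC[C@H]2[C@](C)(CCC[C@]2(C)C(=O)OC)[C@H]1CCC(C(=O)OCC)P(=O)(OCC)OCC
F6 | step 16 | 16-ethyl 19-methyl (13E)-15-(tert-butyldimethylsilyloxy)-5β-labda-8(17),13-diene-16,19-dioate | C=C1CC[C@H]2[C@](C)(CCC[C@]2(C)C(=O)OC)[C@H]1CC/C(=C\CO[Si](C)(C)C(C)(C)C)C(=O)OCC
F7 | step 16 | methyl (13E)-15-(tert-butyldimethylsilyloxy)-16-hydroxy-5β-labda-8(17),13-dien-19-oate | C=C1CC[C@H]2[C@](C)(CCC[C@]2(C)C(=O)OC)[C@H]1CC/C(=C\CO[Si](C)(C)C(C)(C)C)CO
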